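The violet run is this very flask, followed up to 8.00 h, so you need its course over the next 12.0 h.

the same everywhere: substrate 30 mM; partner 31.5 mM
- violet: the very flask that is asked about, followed so far
- flask: time 20 h

violet run (percent of the substrate charged)

| time / h | isomer of the product / % | side product / % | intermediate A / % | substrate / % | target / % | intermediate B / % |
|---|---|---|---|---|---|---|
| 0.667 | 0 | 25.0 | 10.9 | 62.9 | 0 | 1.2 |
| 2.00 | 0.2 | 45.5 | 8.8 | 42.3 | 0 | 3.7 |
| 4.00 | 0.2 | 60.7 | 5.2 | 30.5 | 0 | 3.7 |
| 6.00 | 0.4 | 69.3 | 3.6 | 23.7 | 1.1 | 2.6 |
| 8.00 | 0 | 75.5 | 2.6 | 19.3 | 0 | 2.0 |

(scatter of a reading: 0.3 percentage points)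

1. the species that holds most of what was charged as substrate, at 20 h (intermediate B / substrate / isomer of the product / target / side product / intermediate A)
2. the largest share itself, whichever of these holds it, in percent of the substrate charged

- the numbers in the tables scatter by 0.3 percentage points (one standard deviation)

The readings at 8.00 h add up to 99.4 %, so I take side product as the charge minus substrate and intermediates A and B, and you ask which of these must be known well. The partner's excess is 5.00 %. Take substrate first: at half the pace after the last reading, it ends at 12.0 %. Dropping that excess gives 9.25 %. Intermediates A and B together fell from 8.90 % to 4.60 % in 4.00 h; continued so, they reach 0.635 %.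

Now the number. Take substrate and partner as used one for one, second order. Then the logarithm of partner over substrate climbs in a straight line. The readings at 2.00 h and 8.00 h give 13.2 /M/h for the pairing constant, the climb of that logarithm per hour divided by the difference of the charges. Carried forward, substrate ends at 8.39 %, which leaves me 91.0 % of side product. The forecast says side product at 89.5 %, lower than mine: “The mass balance closes, so nearly everything else ends up as side product”.

The flask gives side product at 90.5 %, with substrate at 7.99 %.

    target ⇌ isomer of the product (K = 0.630, k = 0.00340 /min)
    substrate + partner ⇌ intermediate A (K = 13.0 /M, k = 0.220 /M/min)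
    intermediate A → target (k = 2.20 × 10⁻⁴ /min)
    substrate + partner → side product (k = 0.320 /M/min)
    partner + intermediate A ⇌ intermediate B (K = 51.0 /M, k = 0.250 /M/min)

Between the last reading and 20.0 h, this flask's pairing constant reads 14.2 /M/h, higher than the 13.2 /M/h carried forward. The neighbour flask charged with 75 mM of substrate has partner as its limiting reagent. There the logarithm, now substrate over partner, starts at 0.868 and climbs by 11.5, so I reckon 58.0 % of its substrate left. That neighbour holds substrate at 58 %, side product at 41.6 %, and partner at 0.049 % of its own charge.

The readings are simulated with constants of no real substance; the scatter is artificial.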